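Count the flask in drain times before you commit the gamma run.

| flask | substrate | partner | free catalyst | time |
|---|---|---|---|---|
| alpha | 0.400 M | 0.400 M | 0.0200 M |  |
| zeta | 0.160 M | 0.160 M | 0.0200 M |  |
| beta | 0.400 M | 1.20 M | 0.0200 M |  |
| delta | 0.800 M | 0.400 M | 0.0200 M |  |
| gamma | 2.60 M | 0.400 M | 0.0200 M | 14 min |

| run | time / min | [target] / M |
|---|---|---|
| alpha run | 2.3 | 0.0508 |
| alpha run | 4.7 | 0.1027 |
| alpha run | 7.0 | 0.1506 |
| alpha run | 9.3 | 0.1954 |
| alpha run | 12 | 0.2433 |
| alpha run | 14 | 0.2736 |
| zeta run | 2.3 | 0.0331 |
| zeta run | 4.7 | 0.0664 |
| zeta run | 7.0 | 0.0938 |
| zeta run | 9.3 | 0.1179 |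
| zeta run | 12 | 0.1327 |
| zeta run | 14 | 0.1401 |
| beta run | 2.3 | 0.0288 |
| beta run | 4.7 | 0.0555 |
| beta run | 7.0 | 0.0803 |
| beta run | 9.3 | 0.1052 |
| beta run | 12 | 0.1319 |
| beta run | 14 | 0.1498 |
| delta run | 2.3 | 0.0513 |
| delta run | 4.7 | 0.1147 |
| delta run | 7.0 | 0.1679 |
| delta run | 9.3 | 0.2175 |
| delta run | 12 | 0.2681 |
| delta run | 14 | 0.3020 |

(each reading ± 0.001 M)

- Overall: substrate + partner -> target, with free catalyst as catalyst.
- Constant volume, constant temperature.
- Readings of a species count what is bound in complexes too.
- An order is taken over about fifteen percent of the charge, up and down.

- the exponent of [substrate] in the starting rate at the charge of the alpha run (at the point where two percent of the substrate have become target) (one fixed amount of target, the same in the runs compared)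
- the exponent of [partner] in the starting rate at the charge of the alpha run (at the point where two percent of the substrate have become target)
- the zeta run starts with 0.240 M less of substrate and of partner than the alpha run, and with no target. Compared where both hold the same amount of substrate, once fifteen percent of what the zeta run was charged with has turned into target, is the zeta run faster, slower or alike (within a tenth)?
- target in the gamma run at 14 min, as a share of the substrate charged

For the alpha run, the charge of the limiting reagent divided by the rate up to the first reading is 18.1 min. Call this the drain time: how long the limiting charge lasts if the first rate holds.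

| run | limiting charge | first rate | drain time |
|---|---|---|---|
| alpha | c(partner) 0.400 M | 0.0221 M min⁻¹ | 18.1 min |
| zeta | c(partner) 0.160 M | 0.0144 M min⁻¹ | 11.1 min |
| beta | c(substrate) 0.400 M | 0.0125 M min⁻¹ | 31.9 min |
| delta | c(partner) 0.400 M | 0.0223 M min⁻¹ | 17.9 min |

Read down from alpha. The zeta run holds 0.400 of alpha's charges but keeps 0.652 of its first rate, so it drains sooner than alpha. The beta run has alpha's limiting charge with 3.00 times the partner, and its drain time is 1.76 times alpha's, so excess partner costs time. The delta run has twice the substrate of alpha, yet its drain time is about the same.

The gamma run has delta's c(partner) and much more substrate. My own reckoning is a guess: that excess substrate there costs the factor that excess partner cost in beta. That gives the gamma run a drain time of 31.6 min. Shrinking delta's target at 14 min by the same factor gives 6.59% of the substrate charged.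

The forecast is higher than my figure: 0.3 for the substrate order, −0.15 for the partner order, alike for the comparison of zeta with alpha, and 7.5% for the gamma run. One of its grounds: “tripling it nearly halves the rate, so excess partner inhibits”.

The flask gives 0.47, −0.16, alike and 6.78%.

    free catalyst + substrate → catalyst-substrate complex (21.24 M⁻¹ min⁻¹)
    catalyst-substrate complex + partner → loaded catalyst (69.60 M⁻¹ min⁻¹)
    loaded catalyst → target + free catalyst (12.66 min⁻¹)
    substrate + partner ⇌ idle substrate-reagent adduct, settled at all times (9.940 M⁻¹)
    free catalyst + substrate ⇌ idle catalyst-substrate complex, settled at all times (7.740 M⁻¹)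

The forecast and the flask part on the substrate order, 0.3 against 0.47. In the gamma run, 6.78% is 0.176 M of target at 14 min. The association of free catalyst and substrate to idle catalyst-substrate complex moves the readings by 59 in units of the scatter, as a root mean square. Now use the drain time on the time at which target reaches 0.5 of the substrate charged. For the alpha run, 0.5 of a drain time is 9.05 min, and the flask takes 9.57 min. For the beta run it is 15.9 min, and the flask takes longer, at 20.1 min.

(The readings stem from a simulated flask with constants of no real substance; the scatter is artificial.)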